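Readings and results are calculated on assumed constants, and the scatter is random.

The target is being made in green, red, blue and violet, closed, stirred, isothermal flasks that hold the same catalyst and added ligand over different charges of starting material, and whoever arrives at 12 min has to know how much target then stands free in solution.

| setting | north | east | green | red | blue | violet |
|---|---|---|---|---|---|---|
| starting material | 0.022 M | 0.76 M | 0.030 M | 0.10 M | 0.30 M | 1.0 M |
| catalyst | 1 mM | 1 mM | 1.0 mM | 1.0 mM | 1.0 mM | 1.0 mM |
| added ligand | 0.64 mM | 0.64 mM | 0.64 mM | 0.64 mM | 0.64 mM | 0.64 mM |
| remark | run made earlier | run made earlier |  |  |  |  |
| time |  |  | 12 min | 12 min | 12 min | 12 min |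

| run | time / min | target / % | starting material / % |
|---|---|---|---|
| north | 2.00 | 15 | 81 |
| north | 4.00 | 27 | 72 |
| north | 6.00 | 39 | 57 |
| north | 8.00 | 41 | 52 |
| east | 0.667 | 4 | 94 |
| east | 1.50 | 12 | 88 |
| east | 4.00 | 29 | 69 |
| east | 8.00 | 48 | 47 |

(standard deviation of a reading: 2 percentage points)

- the analysis behind the earlier runs scatters by 2 percentage points, standard deviation
- a reading or a percentage of target counts all its forms, free or not
- the concentration of target that is asked is that of its free form alone
- "hardly changes" means that all values lie within two and a half points (for a concentration: within two and a half percent of the largest)

- [target] (only what is free in solution) at the end for green, red, blue, violet, in this order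
- the shape of the row from first to last (hardly changes / rises, then falls / falls, then rises / rises all the way / falls all the way)

The runs so far are read through the fraction of starting material lost per minute, ln(charge/left) divided by the time. North at 8.00 min gives 0.0817 min⁻¹, while east, with a charge 34.5 times larger, gives 0.0944 min⁻¹, so their mean, k = 0.0881 min⁻¹, serves as the pseudo-first-order constant of the starting material. If catalyst and added ligand come to terms quickly, they leave a free catalyst that does not depend on the charge of starting material, and k is that free catalyst times a rate constant. Both earlier runs carried 1 mM of catalyst and 0.64 mM of added ligand, so k belongs to that pair, and neither should be topped up.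

By my reckoning, a share exp(−kt) = 34.8 % of the starting material stands at time t = 12 min, so 0.0196 M has reacted in green and 0.652 M in violet, figures for starting material consumed rather than for free target. The forecast gives less than that: 0.0185 M, 0.0625 M, 0.188 M and 0.63 M, a row that rises all the way, in its own words: “Free target therefore rises all the way, roughly in proportion to charge.”

The flasks give 0.0162 M, 0.0539 M, 0.0865 M and 0.0943 M, a row that rises all the way.

    starting material + catalyst → catalyst + target (k = 130 L mol⁻¹ min⁻¹)
    catalyst + added ligand ⇌ idle complex, settled at all times (K = 1300 L mol⁻¹)
    target → over-reaction product (k = 0.0300 min⁻¹)
    crystals ⇌ target, rate k4*(cs4 - [target]) while solid is left; crystals form when [target] > cs4 (solubility = 0.0840 M, k = 2.80 min⁻¹)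

Violet at 12.0 min counts 62.8 % of its charge as target and holds 53.3 % of its charge as crystals, which are counted in that target, and its free target is less than the forecast's. The share reckoned above stands against 34 % of starting material in green. For 6.00 min, exp(−kt) gives 58.9 %, and violet then holds 58.1 %.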